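**Assumption:** hypothamnolic acid has no stereocentres, so it is achiral and "single enantiomer" is moot. Commercial orsellinic acid and atraric acid (methyl 2,4-dihydroxy-3,6-dimethylbenzoate) are taken as available.

## Retrosynthetic overview
- Target **1** comes from the benzyl-protected aldehyde depside **2** by Pinnick oxidation of the CHO to CO2H, then hydrogenolysis of the benzyl ether and benzyl ester.
- Depside **2** comes from the ester coupling (TFAA method) of acid **3** (3-formyl-2-hydroxy-4-methoxy-6-methylbenzoic acid) with hydroquinone **4** (benzyl 4-benzyloxy-2,5-dihydroxy-3,6-dimethylbenzoate). The chelated 2-OH of **4** is unreactive, so only the 5-OH is acylated.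
- **3** comes from orsellinic acid **5** by benzyl ester formation, 4-O-methylation, chelation-directed ortho-formylation and hydrogenolysis.
- **4** comes from atraric acid **6** by hydrolysis, benzylation, Fremy oxidation to a quinone and reduction.
- No ring is constructed: both benzene rings come from commercial phenols, and the only new bond between the halves is the depside ester.

## Route

**Step 1**
Reactants: 5 (orsellinic acid, 2,4-dihydroxy-6-methylbenzoic acid)
Product: 7 (benzyl 2,4-dihydroxy-6-methylbenzoate)
Conditions: BnBr, NaHCO3, DMF, rt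
Reagents that add atoms: benzyl bromide, BrCc1ccccc1
Why: under weak base the carboxylate is the main nucleophile, so SN2 O-benzylation gives the ester (Williamson-type esterification) without touching the phenols.

**Step 2**
Reactants: 7
Product: 8 (benzyl 2-hydroxy-4-methoxy-6-methylbenzoate, benzyl everninate)
Conditions: MeI, K2CO3, acetone, 50 °C
Reagents that add atoms: methyl iodide, CI
Why: the 2-OH is locked in a hydrogen bond to the ester carbonyl, so the more acidic 4-OH is selectively O-methylated (Williamson ether synthesis).

**Step 3**
Reactants: 8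
Product: 9 (benzyl 3-formyl-2-hydroxy-4-methoxy-6-methylbenzoate)
Conditions: MgCl2, Et3N, (CH2O)n, MeCN, reflux
Reagents that add atoms: paraformaldehyde, C=O
Why: the magnesium phenoxide directs formylation to the ortho position, and C1 is blocked by the ester, so only C3 reacts (ortho-formylation of phenols).

**Step 4**
Reactants: 9
Product: 3 (3-formyl-2-hydroxy-4-methoxy-6-methylbenzoic acid)
Conditions: H2 (1 atm), 10% Pd/C, EtOAc, rt, short time
Reagents that add atoms: none
Why: the benzyl ester is cleaved (hydrogenolysis) much faster than the chelated, electron-rich aryl aldehyde is reduced.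

**Step 5**
Reactants: 6 (atraric acid, methyl 2,4-dihydroxy-3,6-dimethylbenzoate)
Product: 10 (2,4-dihydroxy-3,6-dimethylbenzoic acid)
Conditions: KOH, H2O, 100 °C, N2; then HCl, 0 °C
Reagents that add atoms: water, O
Why: forcing saponification is needed for this di-ortho-substituted ester, and it is done early, before the sensitive depside exists.

**Step 6**
Reactants: 10
Product: 11 (benzyl 4-(benzyloxy)-2-hydroxy-3,6-dimethylbenzoate)
Conditions: BnBr (2.2 equiv), K2CO3, DMF, rt
Reagents that add atoms: benzyl bromide, BrCc1ccccc1
Why: the carboxylate and the free 4-OH are alkylated, while the chelated 2-OH stays free (Williamson alkylation).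

**Step 7**
Reactants: 11
Product: 12 (2-benzyloxycarbonyl-5-benzyloxy-3,6-dimethyl-1,4-benzoquinone)
Conditions: Fremy's salt, KH2PO4 buffer, acetone/H2O, rt
Reagents that add atoms: Fremy's salt, [O]N(S(=O)(=O)[O-])S(=O)(=O)[O-].[K+].[K+]; water, O (the quinone oxygen comes from water)
Why: the only free ring position, C5, is para to the 2-OH, so Teuber (Fremy) oxidation installs the C5 oxygen regioselectively.

**Step 8**
Reactants: 12
Product: 4 (benzyl 4-(benzyloxy)-2,5-dihydroxy-3,6-dimethylbenzoate)
Conditions: Na2S2O4, EtOAc/H2O, rt, N2; use the product immediately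
Reagents that add atoms: none
Why: dithionite reduces the quinone to the hydroquinone; the 2-OH is chelated and the 4-OBn is fixed, so only the 5-OH is available for acylation.

**Step 9**
Reactants: 3 and 4
Product: 2 (benzyl 4-(benzyloxy)-5-[(3-formyl-2-hydroxy-4-methoxy-6-methylbenzoyl)oxy]-2-hydroxy-3,6-dimethylbenzoate)
Conditions: TFAA, TFA, 0 °C to rt, N2
Reagents that add atoms: none (TFAA only activates the acid)
Why: the Sala–Sargent TFAA-mediated depside esterification forms a mixed anhydride or acylium from the hindered acid, which acylates the free 5-OH while the hydrogen-bonded 2-OH groups stay untouched.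

**Step 10**
Reactants: 2
Product: 13 (benzyl-protected 3-carboxy depside)
Conditions: NaClO2, NaH2PO4, 2-methyl-2-butene, t-BuOH/H2O, rt
Reagents that add atoms: sodium chlorite, [Na+].[O-]Cl=O
Why: Pinnick oxidation converts the aldehyde to the acid; the ester, benzyl groups and aryl methyl ether are inert, and the alkene scavenges HOCl.

**Step 11**
Reactants: 13
Product: 1 (hypothamnolic acid)
Conditions: H2 (1 atm), 10% Pd/C, THF, rt
Reagents that add atoms: none
Why: hydrogenolysis removes the benzyl ester and benzyl ether (toluene is the by-product), leaving the aryl ester and OMe intact. No stereocentres are involved.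

## Compound list
1 | hypothamnolic acid | COc1cc(C)c(C(=O)Oc2c(C)c(C(=O)O)c(O)c(C)c2O)c(O)c1C(=O)O | target
2 | benzyl-protected 3-formyl depside | COc1cc(C)c(C(=O)Oc2c(C)c(C(=O)OCc3ccccc3)c(O)c(C)c2OCc2ccccc2)c(O)c1C=O | intermediate
3 | 3-formyl-2-hydroxy-4-methoxy-6-methylbenzoic acid | COc1cc(C)c(C(=O)O)c(O)c1C=O | intermediate
4 | benzyl 4-(benzyloxy)-2,5-dihydroxy-3,6-dimethylbenzoate | O=C(OCc1ccccc1)c1c(O)c(C)c(OCc2ccccc2)c(O)c1C | intermediate
5 | orsellinic acid | Cc1cc(O)cc(O)c1C(=O)O | starting material
6 | atraric acid (methyl 2,4-dihydroxy-3,6-dimethylbenzoate) | COC(=O)c1c(O)c(C)c(O)cc1C | starting material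
7 | benzyl orsellinate | Cc1cc(O)cc(O)c1C(=O)OCc1ccccc1 | intermediate
8 | benzyl everninate | COc1cc(C)c(C(=O)OCc2ccccc2)c(O)c1 | intermediate
9 | benzyl 3-formyl-2-hydroxy-4-methoxy-6-methylbenzoate | COc1cc(C)c(C(=O)OCc2ccccc2)c(O)c1C=O | intermediate
10 | 2,4-dihydroxy-3,6-dimethylbenzoic acid | Cc1cc(O)c(C)c(O)c1C(=O)O | intermediate
11 | benzyl 4-(benzyloxy)-2-hydroxy-3,6-dimethylbenzoate | O=C(OCc1ccccc1)c1c(C)cc(OCc2ccccc2)c(C)c1O | intermediate
12 | 2-benzyloxycarbonyl-5-benzyloxy-3,6-dimethyl-1,4-benzoquinone | O=C1C(C(=O)OCc2ccccc2)=C(C)C(=O)C(OCc2ccccc2)=C1C | intermediate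
13 | benzyl-protected 3-carboxy depside | COc1cc(C)c(C(=O)Oc2c(C)c(C(=O)OCc3ccccc3)c(O)c(C)c2OCc2ccccc2)c(O)c1C(=O)O | intermediate

## Totals
Total steps: 11. Longest linear sequence: 7 steps (5→7→8→9→3→2→13→1, or equally 6→10→11→12→4→2→13→1).

## Three steps most likely to fail
1. **Step 7 (Fremy oxidation of an electron-poor salicylate).** Yield or regiochemistry may be poor. Fallback: install the C5 oxygen by formylation at C5 of 11 (Vilsmeier), then mCPBA Baeyer–Villiger (Dakin-type) to the aryl formate, then mild methanolysis. This gives the same hydroquinone 4 by a different bond-forming logic.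
2. **Step 9 (esterification onto a phenol flanked by OBn and Me, using a 2,6-disubstituted acid).** Fallback: switch from the TFAA mixed anhydride to Yamaguchi or Steglich coupling, using a 2-O-benzyl-protected version of acid 3 made through the allyl-ester variant (allyl everninate, formylation, Pd(0) deallylation, with 2-OBn introduced before deallylation). The extra 2-OBn is removed in the final hydrogenolysis.
3. **Step 4 (hydrogenolysis of the benzyl ester with the aldehyde present).** Over-reduction of the CHO is possible. Fallback: use an allyl ester in place of the benzyl ester in Steps 1–3, and cleave it with Pd(PPh3)4/PhSiH3 or a Pd(0) transfer system, which leaves the aldehyde alone.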